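**Retrosynthetic overview**
- Isospiculoic acid A is reached from its allyl ester in which the ring ketone is still a silyl-protected carbinol (endgame: desilylation, oxidation, Pd-mediated deallylation).
- Both rings form in one step: an ester-endo intramolecular Diels–Alder reaction of a linear (E)-enoate / (E,E,E)-phenyltriene closes the six-membered ring and, through the three-carbon tether, the five-membered ring, setting four stereocentres.
- The tetraene comes from a protected anti,syn stereotriad (ethyl, silyloxy, methyl) by three Wittig reactions with one α-ethyl phosphorane and one benzylphosphonate olefination.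
- The stereotriad comes from Sharpless epoxidation of an (E)-allylic alcohol and CuI-catalysed ethyl Grignard opening of the epoxide.
- The first stereocentre comes from ene-reductase reduction of achiral methyl 2-(hydroxymethyl)acrylate to the (R)-hydroxy ester.

TBS = tert-butyldimethylsilyl; TBSO = tert-butyldimethylsilyloxy.
Assumption: a preparative ene-reductase preparation that gives the (R)-ester from methyl 2-(hydroxymethyl)acrylate is at hand; this outcome and the stereoselectivities quoted below are expectations from known chemistry, not verified results.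

**Route**

Step 1
Reactants: 1 methyl 2-(hydroxymethyl)acrylate
Product: 2 methyl (R)-3-hydroxy-2-methylpropanoate
Conditions: ene-reductase (Old Yellow Enzyme family), NAD+ (cat.), formate dehydrogenase, HCO2Na, KH2PO4/K2HPO4 buffer pH 7.5, 30 °C
Reagents that add atoms: none
Why: Catalytic asymmetric (biocatalytic) C=C reduction by a flavin-dependent ene-reductase, in which hydride adds to the terminal CH2 and an active-site residue protonates C2 on one face only, sets the first stereocentre as R in high ee from an achiral acrylate while formate dehydrogenase recycles NADH.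

Step 2
Reactants: 2 methyl (R)-3-hydroxy-2-methylpropanoate; 3 tert-butyldimethylsilyl chloride
Product: 4 methyl (R)-3-(TBSO)-2-methylpropanoate
Conditions: imidazole, DMF, 0 °C to rt
Reagents that add atoms: tert-butyldimethylsilyl chloride, CC(C)(C)[Si](C)(C)Cl
Why: Imidazole-mediated silyl ether formation on the primary alcohol does not touch the α-stereocentre and gives a group that survives every step up to step 21.

Step 3
Reactants: 4 methyl (R)-3-(TBSO)-2-methylpropanoate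
Product: 5 (S)-3-(TBSO)-2-methylpropan-1-ol
Conditions: iBu2AlH (2.2 equiv), CH2Cl2, −78 to 0 °C
Reagents that add atoms: none
Why: Hydride reduction of the ester to the primary alcohol leaves the silyl ether and the stereocentre intact (the descriptor becomes S only through the priority rules).

Step 4
Reactants: 5 (S)-3-(TBSO)-2-methylpropan-1-ol
Product: 6 (R)-3-(TBSO)-2-methylpropanal
Conditions: Dess–Martin periodinane, NaHCO3, CH2Cl2, 0 °C to rt
Reagents that add atoms: none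
Why: Dess–Martin oxidation under buffered conditions gives the configurationally labile α-methyl aldehyde without racemisation, and it is used at once.

Step 5
Reactants: 6 (R)-3-(TBSO)-2-methylpropanal; 7 ethyl (triphenylphosphoranylidene)acetate
Product: 8 ethyl (S,E)-5-(TBSO)-4-methylpent-2-enoate
Conditions: CH2Cl2, rt
Reagents that add atoms: ethyl (triphenylphosphoranylidene)acetate, CCOC(=O)C=P(c1ccccc1)(c1ccccc1)c1ccccc1
Why: Wittig olefination with a stabilised ylide gives the (E)-enoate with high selectivity under neutral conditions that do not epimerise the α-stereocentre.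

Step 6
Reactants: 8 ethyl (S,E)-5-(TBSO)-4-methylpent-2-enoate
Product: 9 (S,E)-5-(TBSO)-4-methylpent-2-en-1-ol
Conditions: iBu2AlH (2.2 equiv), CH2Cl2, −78 °C
Reagents that add atoms: none
Why: 1,2-Reduction of the enoate by iBu2AlH gives the (E)-allylic alcohol needed for directed epoxidation.

Step 7
Reactants: 9 (S,E)-5-(TBSO)-4-methylpent-2-en-1-ol; 10 tert-butyl hydroperoxide
Product: 11 [(2S,3S)-3-[(2R)-1-(TBSO)propan-2-yl]oxiran-2-yl]methanol
Conditions: Ti(OiPr)4 (10 mol%), L-(+)-diethyl tartrate (12 mol%), molecular sieves 4 Å, CH2Cl2, −20 °C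
Reagents that add atoms: tert-butyl hydroperoxide, CC(C)(C)OO
Why: Sharpless asymmetric epoxidation with the Ti(OiPr)4/L-(+)-diethyl tartrate catalyst transfers oxygen to the alkene face that gives the (2S,3S)-epoxide of an (E)-allylic alcohol, and this reagent control places the new C–O bond syn to the existing methyl group.

Step 8
Reactants: 11 [(2S,3S)-3-[(2R)-1-(TBSO)propan-2-yl]oxiran-2-yl]methanol; 12 ethylmagnesium bromide
Product: 13 (2R,3S,4R)-5-(TBSO)-2-ethyl-4-methylpentane-1,3-diol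
Conditions: EtMgBr (4 equiv), CuI (20 mol%), THF/Et2O, −40 to −10 °C; aq. NH4Cl
Reagents that add atoms: ethylmagnesium bromide, CC[Mg]Br
Why: CuI-catalysed SN2 opening of the 2,3-epoxy alcohol occurs at C2, away from the branched C3 substituent, with inversion, so the trans-epoxide gives the 2,3-anti ethyl/hydroxyl pair and completes the anti,syn stereotriad as a 1,3-diol.

Step 9
Reactants: 13 (2R,3S,4R)-5-(TBSO)-2-ethyl-4-methylpentane-1,3-diol; 14 pivaloyl chloride
Product: 15 (2R,3S,4R)-5-(TBSO)-2-ethyl-3-hydroxy-4-methylpentyl pivalate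
Conditions: pyridine, CH2Cl2, 0 °C
Reagents that add atoms: pivaloyl chloride, CC(C)(C)C(=O)Cl
Why: Acylation with the bulky acid chloride is selective for the primary hydroxyl and leaves the hindered secondary one free.

Step 10
Reactants: 15 (2R,3S,4R)-5-(TBSO)-2-ethyl-3-hydroxy-4-methylpentyl pivalate; 16 tert-butyldimethylsilyl trifluoromethanesulfonate
Product: 17 (2R,3S,4R)-3,5-bis(TBSO)-2-ethyl-4-methylpentyl pivalate
Conditions: 2,6-lutidine, CH2Cl2, −78 to 0 °C
Reagents that add atoms: tert-butyldimethylsilyl trifluoromethanesulfonate, CC(C)(C)[Si](C)(C)OS(=O)(=O)C(F)(F)F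
Why: The silyl triflate silylates the hindered secondary alcohol (silyl ether formation), masking the future ketone oxygen so that the two flanking stereocentres cannot epimerise later.

Step 11
Reactants: 17 (2R,3S,4R)-3,5-bis(TBSO)-2-ethyl-4-methylpentyl pivalate
Product: 18 (2R,3S,4R)-3,5-bis(TBSO)-2-ethyl-4-methylpentan-1-ol
Conditions: iBu2AlH (2.5 equiv), CH2Cl2, −78 °C
Reagents that add atoms: none
Why: Reductive cleavage of the pivalate by iBu2AlH frees the primary alcohol while both silyl ethers survive.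

Step 12
Reactants: 18 (2R,3S,4R)-3,5-bis(TBSO)-2-ethyl-4-methylpentan-1-ol
Product: 19 (2S,3S,4R)-3,5-bis(TBSO)-2-ethyl-4-methylpentanal
Conditions: Dess–Martin periodinane, NaHCO3, CH2Cl2, 0 °C to rt
Reagents that add atoms: none
Why: Dess–Martin oxidation gives the α-ethyl aldehyde without epimerisation.

Step 13
Reactants: 20 propyltriphenylphosphonium bromide; 21 allyl chloroformate
Product: 24 allyl 2-(triphenylphosphoranylidene)butanoate, via propylidene(triphenyl)phosphorane 22 (not isolated), via [1-(allyloxycarbonyl)propyl]triphenylphosphonium chloride 23 (not isolated)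
Conditions: NaN(SiMe3)2 (1.0 equiv), THF, 0 °C; ylide solution added to 21 in THF, −78 °C to rt; then aq. NaOH, CH2Cl2, rt
Reagents that add atoms: allyl chloroformate, C=CCOC(=O)Cl
Why: Deprotonation gives the non-stabilised ylide, C-acylation by the chloroformate (alkoxycarbonylation of a phosphorus ylide) gives the ester phosphonium salt, and NaOH converts it into the stabilised α-ethyl ylide, all from achiral materials.

Step 14
Reactants: 19 (2S,3S,4R)-3,5-bis(TBSO)-2-ethyl-4-methylpentanal; 24 allyl 2-(triphenylphosphoranylidene)butanoate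
Product: 25 allyl (2E,4R,5R,6R)-5,7-bis(TBSO)-2,4-diethyl-6-methylhept-2-enoate
Conditions: toluene, 90 °C
Reagents that add atoms: allyl 2-(triphenylphosphoranylidene)butanoate, CCC(C(=O)OCC=C)=P(c1ccccc1)(c1ccccc1)c1ccccc1
Why: Wittig olefination with the stabilised α-ethyl ylide gives the (E)-trisubstituted enoate (chain trans to the ester) under neutral conditions that keep the α-ethyl stereocentre.

Step 15
Reactants: 25 allyl (2E,4R,5R,6R)-5,7-bis(TBSO)-2,4-diethyl-6-methylhept-2-enoate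
Product: 26 (2E,4R,5R,6R)-5,7-bis(TBSO)-2,4-diethyl-6-methylhept-2-en-1-ol
Conditions: iBu2AlH (2.5 equiv), CH2Cl2, −78 °C
Reagents that add atoms: none
Why: Reduction of the allyl ester by iBu2AlH gives the (E)-allylic alcohol and leaves the silyl ethers untouched.

Step 16
Reactants: 26 (2E,4R,5R,6R)-5,7-bis(TBSO)-2,4-diethyl-6-methylhept-2-en-1-ol
Product: 27 (2E,4R,5R,6R)-5,7-bis(TBSO)-2,4-diethyl-6-methylhept-2-enal
Conditions: Dess–Martin periodinane, NaHCO3, CH2Cl2, 0 °C
Reagents that add atoms: none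
Why: Dess–Martin oxidation of the allylic alcohol gives the enal without E/Z isomerisation.

Step 17
Reactants: 27 (2E,4R,5R,6R)-5,7-bis(TBSO)-2,4-diethyl-6-methylhept-2-enal; 24 allyl 2-(triphenylphosphoranylidene)butanoate
Product: 28 allyl (2E,4E,6R,7R,8R)-7,9-bis(TBSO)-2,4,6-triethyl-8-methylnona-2,4-dienoate
Conditions: toluene, 100 °C
Reagents that add atoms: allyl 2-(triphenylphosphoranylidene)butanoate, CCC(C(=O)OCC=C)=P(c1ccccc1)(c1ccccc1)c1ccccc1
Why: A second Wittig olefination with the same stabilised ylide adds the next (E)-trisubstituted double bond, placing the ester carbon trans to the chain as the later styryl group must be.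

Step 18
Reactants: 28 allyl (2E,4E,6R,7R,8R)-7,9-bis(TBSO)-2,4,6-triethyl-8-methylnona-2,4-dienoate
Product: 29 (2E,4E,6R,7R,8R)-7,9-bis(TBSO)-2,4,6-triethyl-8-methylnona-2,4-dien-1-ol
Conditions: iBu2AlH (2.5 equiv), CH2Cl2, −78 °C
Reagents that add atoms: none
Why: 1,2-Reduction of the dienoate by iBu2AlH gives the dienol with both double bonds unchanged.

Step 19
Reactants: 29 (2E,4E,6R,7R,8R)-7,9-bis(TBSO)-2,4,6-triethyl-8-methylnona-2,4-dien-1-ol
Product: 30 (2E,4E,6R,7R,8R)-7,9-bis(TBSO)-2,4,6-triethyl-8-methylnona-2,4-dienal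
Conditions: Dess–Martin periodinane, NaHCO3, CH2Cl2, 0 °C
Reagents that add atoms: none
Why: Dess–Martin oxidation gives the dienal without touching the diene geometry or the silyl ethers.

Step 20
Reactants: 30 (2E,4E,6R,7R,8R)-7,9-bis(TBSO)-2,4,6-triethyl-8-methylnona-2,4-dienal; 31 diethyl benzylphosphonate
Product: 33 (2R,3R,4R,5E,7E,9E)-1,3-bis(TBSO)-4,6,8-triethyl-2-methyl-10-phenyldeca-5,7,9-triene, via sodium (diethoxyphosphoryl)(phenyl)methanide 32 (not isolated)
Conditions: NaN(SiMe3)2, THF, −78 to 0 °C; then 30, 0 °C to rt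
Reagents that add atoms: diethyl benzylphosphonate, CCOP(=O)(Cc1ccccc1)OCC
Why: Horner–Wadsworth–Emmons olefination with the semi-stabilised benzylphosphonate anion gives the (E)-styryl double bond and completes the (E,E,E)-1-phenyltriene.

Step 21
Reactants: 33 (2R,3R,4R,5E,7E,9E)-1,3-bis(TBSO)-4,6,8-triethyl-2-methyl-10-phenyldeca-5,7,9-triene
Product: 34 (2R,3R,4R,5E,7E,9E)-3-(TBSO)-4,6,8-triethyl-2-methyl-10-phenyldeca-5,7,9-trien-1-ol
Conditions: HF·pyridine, pyridine, THF, 0 °C to rt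
Reagents that add atoms: none
Why: Buffered fluoride desilylation removes the unhindered primary silyl ether much faster than the secondary one, which is flanked by two branched carbons.

Step 22
Reactants: 34 (2R,3R,4R,5E,7E,9E)-3-(TBSO)-4,6,8-triethyl-2-methyl-10-phenyldeca-5,7,9-trien-1-ol
Product: 35 (2S,3R,4R,5E,7E,9E)-3-(TBSO)-4,6,8-triethyl-2-methyl-10-phenyldeca-5,7,9-trienal
Conditions: Dess–Martin periodinane, NaHCO3, CH2Cl2, 0 °C
Reagents that add atoms: none
Why: Dess–Martin oxidation gives the α-methyl aldehyde, which is used at once to avoid epimerisation.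

Step 23
Reactants: 35 (2S,3R,4R,5E,7E,9E)-3-(TBSO)-4,6,8-triethyl-2-methyl-10-phenyldeca-5,7,9-trienal; 24 allyl 2-(triphenylphosphoranylidene)butanoate
Product: 37 allyl (1R,2S,3R,3aS,4S,5R,7aS)-2-(TBSO)-1,4,5,7-tetraethyl-3-methyl-5-[(E)-2-phenylethenyl]-2,3,3a,4,5,7a-hexahydro-1H-indene-4-carboxylate, via tetraene ester 36 (not isolated)
Conditions: toluene (degassed), BHT (cat.), 80 °C then 110 °C
Reagents that add atoms: allyl 2-(triphenylphosphoranylidene)butanoate, CCC(C(=O)OCC=C)=P(c1ccccc1)(c1ccccc1)c1ccccc1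
Why: Wittig olefination gives the (E)-2-ethyl enoate, which on further heating undergoes an intramolecular Diels–Alder reaction through the ester-endo transition state in which the allylic hydrogens at C4 and C6 eclipse the neighbouring double bonds (minimised A(1,3) strain), so each tether stereocentre fixes the face of its π-partner and the trans-fused bicycle forms with the four new stereocentres, two of them adjacent quaternary carbons, as drawn.

Step 24
Reactants: 37 allyl (1R,2S,3R,3aS,4S,5R,7aS)-2-(TBSO)-1,4,5,7-tetraethyl-3-methyl-5-[(E)-2-phenylethenyl]-2,3,3a,4,5,7a-hexahydro-1H-indene-4-carboxylate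
Product: 38 allyl (1R,2S,3R,3aS,4S,5R,7aS)-1,4,5,7-tetraethyl-2-hydroxy-3-methyl-5-[(E)-2-phenylethenyl]-2,3,3a,4,5,7a-hexahydro-1H-indene-4-carboxylate
Conditions: aq. HF (48%), MeCN, rt
Reagents that add atoms: none
Why: Acidic fluoride desilylation cleaves the remaining secondary silyl ether, and the freed hydroxyl lies on the face opposite the ester so it cannot lactonise.

Step 25
Reactants: 38 allyl (1R,2S,3R,3aS,4S,5R,7aS)-1,4,5,7-tetraethyl-2-hydroxy-3-methyl-5-[(E)-2-phenylethenyl]-2,3,3a,4,5,7a-hexahydro-1H-indene-4-carboxylate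
Product: 39 allyl (1R,3R,3aS,4S,5R,7aS)-1,4,5,7-tetraethyl-3-methyl-2-oxo-5-[(E)-2-phenylethenyl]-2,3,3a,4,5,7a-hexahydro-1H-indene-4-carboxylate
Conditions: Dess–Martin periodinane, NaHCO3, CH2Cl2, rt
Reagents that add atoms: none
Why: Dess–Martin oxidation gives the cyclopentanone under neutral conditions, and its two α-stereocentres already hold the more stable all-trans arrangement.

Step 26
Reactants: 39 allyl (1R,3R,3aS,4S,5R,7aS)-1,4,5,7-tetraethyl-3-methyl-2-oxo-5-[(E)-2-phenylethenyl]-2,3,3a,4,5,7a-hexahydro-1H-indene-4-carboxylate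
Product: 40 isospiculoic acid A
Conditions: Pd(PPh3)4 (5 mol%), morpholine, THF, rt; aq. citric acid work-up
Reagents that add atoms: none
Why: Tsuji–Trost deallylation, in which Pd(PPh3)4 cleaves the O–allyl bond by oxidative addition and morpholine takes up the allyl group, frees the acid without attack at the very hindered carboxyl carbon and without base that could epimerise the ketone.

**Compound list**

1 | methyl 2-(hydroxymethyl)acrylate | C=C(CO)C(=O)OC | starting material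
2 | methyl (R)-3-hydroxy-2-methylpropanoate | OC[C@@H](C)C(=O)OC | intermediate
3 | tert-butyldimethylsilyl chloride | CC(C)(C)[Si](C)(C)Cl | starting material
4 | methyl (R)-3-(TBSO)-2-methylpropanoate | CC(C)(C)[Si](C)(C)OC[C@@H](C)C(=O)OC | intermediate
5 | (S)-3-(TBSO)-2-methylpropan-1-ol | CC(C)(C)[Si](C)(C)OC[C@@H](C)CO | intermediate
6 | (R)-3-(TBSO)-2-methylpropanal | CC(C)(C)[Si](C)(C)OC[C@@H](C)C=O | intermediate
7 | ethyl (triphenylphosphoranylidene)acetate | CCOC(=O)C=P(c1ccccc1)(c1ccccc1)c1ccccc1 | starting material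
8 | ethyl (S,E)-5-(TBSO)-4-methylpent-2-enoate | CC(C)(C)[Si](C)(C)OC[C@@H](C)/C=C/C(=O)OCC | intermediate
9 | (S,E)-5-(TBSO)-4-methylpent-2-en-1-ol | CC(C)(C)[Si](C)(C)OC[C@@H](C)/C=C/CO | intermediate
10 | tert-butyl hydroperoxide | CC(C)(C)OO | starting material
11 | [(2S,3S)-3-[(2R)-1-(TBSO)propan-2-yl]oxiran-2-yl]methanol | CC(C)(C)[Si](C)(C)OC[C@@H](C)[C@@H]1O[C@H]1CO | intermediate
12 | ethylmagnesium bromide | CC[Mg]Br | starting material
13 | (2R,3S,4R)-5-(TBSO)-2-ethyl-4-methylpentane-1,3-diol | CC(C)(C)[Si](C)(C)OC[C@@H](C)[C@H](O)[C@H](CC)CO | intermediate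
14 | pivaloyl chloride | CC(C)(C)C(=O)Cl | starting material
15 | (2R,3S,4R)-5-(TBSO)-2-ethyl-3-hydroxy-4-methylpentyl pivalate | CC(C)(C)[Si](C)(C)OC[C@@H](C)[C@H](O)[C@H](CC)COC(=O)C(C)(C)C | intermediate
16 | tert-butyldimethylsilyl trifluoromethanesulfonate | CC(C)(C)[Si](C)(C)OS(=O)(=O)C(F)(F)F | starting material
17 | (2R,3S,4R)-3,5-bis(TBSO)-2-ethyl-4-methylpentyl pivalate | CC(C)(C)[Si](C)(C)OC[C@@H](C)[C@H](O[Si](C)(C)C(C)(C)C)[C@H](CC)COC(=O)C(C)(C)C | intermediate
18 | (2R,3S,4R)-3,5-bis(TBSO)-2-ethyl-4-methylpentan-1-ol | CC(C)(C)[Si](C)(C)OC[C@@H](C)[C@H](O[Si](C)(C)C(C)(C)C)[C@H](CC)CO | intermediate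
19 | (2S,3S,4R)-3,5-bis(TBSO)-2-ethyl-4-methylpentanal | CC(C)(C)[Si](C)(C)OC[C@@H](C)[C@H](O[Si](C)(C)C(C)(C)C)[C@H](CC)C=O | intermediate
20 | propyltriphenylphosphonium bromide | [Br-].CCC[P+](c1ccccc1)(c1ccccc1)c1ccccc1 | starting material
21 | allyl chloroformate | C=CCOC(=O)Cl | starting material
22 | propylidene(triphenyl)phosphorane | CCC=P(c1ccccc1)(c1ccccc1)c1ccccc1 | intermediate
23 | [1-(allyloxycarbonyl)propyl]triphenylphosphonium chloride | [Cl-].CCC(C(=O)OCC=C)[P+](c1ccccc1)(c1ccccc1)c1ccccc1 | intermediate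
24 | allyl 2-(triphenylphosphoranylidene)butanoate | CCC(C(=O)OCC=C)=P(c1ccccc1)(c1ccccc1)c1ccccc1 | intermediate
25 | allyl (2E,4R,5R,6R)-5,7-bis(TBSO)-2,4-diethyl-6-methylhept-2-enoate | CC(C)(C)[Si](C)(C)OC[C@@H](C)[C@H](O[Si](C)(C)C(C)(C)C)[C@H](CC)/C=C(CC)/C(=O)OCC=C | intermediate
26 | (2E,4R,5R,6R)-5,7-bis(TBSO)-2,4-diethyl-6-methylhept-2-en-1-ol | CC(C)(C)[Si](C)(C)OC[C@@H](C)[C@H](O[Si](C)(C)C(C)(C)C)[C@H](CC)/C=C(CC)/CO | intermediate
27 | (2E,4R,5R,6R)-5,7-bis(TBSO)-2,4-diethyl-6-methylhept-2-enal | CC(C)(C)[Si](C)(C)OC[C@@H](C)[C@H](O[Si](C)(C)C(C)(C)C)[C@H](CC)/C=C(CC)/C=O | intermediate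
28 | allyl (2E,4E,6R,7R,8R)-7,9-bis(TBSO)-2,4,6-triethyl-8-methylnona-2,4-dienoate | CC(C)(C)[Si](C)(C)OC[C@@H](C)[C@H](O[Si](C)(C)C(C)(C)C)[C@H](CC)/C=C(CC)/C=C(CC)/C(=O)OCC=C | intermediate
29 | (2E,4E,6R,7R,8R)-7,9-bis(TBSO)-2,4,6-triethyl-8-methylnona-2,4-dien-1-ol | CC(C)(C)[Si](C)(C)OC[C@@H](C)[C@H](O[Si](C)(C)C(C)(C)C)[C@H](CC)/C=C(CC)/C=C(CC)/CO | intermediate
30 | (2E,4E,6R,7R,8R)-7,9-bis(TBSO)-2,4,6-triethyl-8-methylnona-2,4-dienal | CC(C)(C)[Si](C)(C)OC[C@@H](C)[C@H](O[Si](C)(C)C(C)(C)C)[C@H](CC)/C=C(CC)/C=C(CC)/C=O | intermediate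
31 | diethyl benzylphosphonate | CCOP(=O)(Cc1ccccc1)OCC | starting material
32 | sodium (diethoxyphosphoryl)(phenyl)methanide | [Na+].CCOP(=O)([CH-]c1ccccc1)OCC | intermediate
33 | (2R,3R,4R,5E,7E,9E)-1,3-bis(TBSO)-4,6,8-triethyl-2-methyl-10-phenyldeca-5,7,9-triene | CC(C)(C)[Si](C)(C)OC[C@@H](C)[C@H](O[Si](C)(C)C(C)(C)C)[C@H](CC)/C=C(CC)/C=C(CC)/C=C/c1ccccc1 | intermediate
34 | (2R,3R,4R,5E,7E,9E)-3-(TBSO)-4,6,8-triethyl-2-methyl-10-phenyldeca-5,7,9-trien-1-ol | OC[C@@H](C)[C@H](O[Si](C)(C)C(C)(C)C)[C@H](CC)/C=C(CC)/C=C(CC)/C=C/c1ccccc1 | intermediate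
35 | (2S,3R,4R,5E,7E,9E)-3-(TBSO)-4,6,8-triethyl-2-methyl-10-phenyldeca-5,7,9-trienal | O=C[C@@H](C)[C@H](O[Si](C)(C)C(C)(C)C)[C@H](CC)/C=C(CC)/C=C(CC)/C=C/c1ccccc1 | intermediate
36 | allyl (2E,4R,5S,6R,7E,9E,11E)-5-(TBSO)-2,6,8,10-tetraethyl-4-methyl-12-phenyldodeca-2,7,9,11-tetraenoate | C=CCOC(=O)/C(CC)=C/[C@@H](C)[C@H](O[Si](C)(C)C(C)(C)C)[C@H](CC)/C=C(CC)/C=C(CC)/C=C/c1ccccc1 | intermediate
37 | allyl (1R,2S,3R,3aS,4S,5R,7aS)-2-(TBSO)-1,4,5,7-tetraethyl-3-methyl-5-[(E)-2-phenylethenyl]-2,3,3a,4,5,7a-hexahydro-1H-indene-4-carboxylate | CCC1=C[C@](/C=C/c2ccccc2)(CC)[C@@](CC)(C(=O)OCC=C)[C@H]2[C@H]1[C@@H](CC)[C@@H](O[Si](C)(C)C(C)(C)C)[C@@H]2C | intermediate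
38 | allyl (1R,2S,3R,3aS,4S,5R,7aS)-1,4,5,7-tetraethyl-2-hydroxy-3-methyl-5-[(E)-2-phenylethenyl]-2,3,3a,4,5,7a-hexahydro-1H-indene-4-carboxylate | CCC1=C[C@](/C=C/c2ccccc2)(CC)[C@@](CC)(C(=O)OCC=C)[C@H]2[C@H]1[C@@H](CC)[C@@H](O)[C@@H]2C | intermediate
39 | allyl (1R,3R,3aS,4S,5R,7aS)-1,4,5,7-tetraethyl-3-methyl-2-oxo-5-[(E)-2-phenylethenyl]-2,3,3a,4,5,7a-hexahydro-1H-indene-4-carboxylate | CCC1=C[C@](/C=C/c2ccccc2)(CC)[C@@](CC)(C(=O)OCC=C)[C@H]2[C@H]1[C@@H](CC)C(=O)[C@@H]2C | intermediate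
40 | isospiculoic acid A, (1R,3R,3aS,4S,5R,7aS)-1,4,5,7-tetraethyl-3-methyl-2-oxo-5-[(E)-2-phenylethenyl]-2,3,3a,4,5,7a-hexahydro-1H-indene-4-carboxylic acid | CCC1=C[C@](/C=C/c2ccccc2)(CC)[C@@](CC)(C(=O)O)[C@H]2[C@H]1[C@@H](CC)C(=O)[C@@H]2C | target

**Step count and risks**

Total steps: 26. Longest linear sequence: 25 steps (steps 1–12 and 14–26; step 13 is the one-step side branch to phosphorane 24).

First risk, step 8: the ethyl group may add at C3 as well as C2 and give a 1,2-diol. The fallback sets out from aldehyde 6 and builds the same stereotriad by a substrate-controlled anti-aldol reaction. Butanoyl chloride and 2,6-dimethylphenol (Et3N, CH2Cl2) give 2,6-dimethylphenyl butanoate F1. Its (E)-enolate, formed with LiN(iPr)2 in THF at −78 °C, adds to 6 through a chair transition state on the Felkin face to give 2,6-dimethylphenyl (2S,3S,4R)-5-(TBSO)-2-ethyl-3-hydroxy-4-methylpentanoate F2. Reduction of F2 with LiAlH4 gives diol 13, where the route is rejoined.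

Second risk, step 17: the Wittig reaction between the hindered, poorly electrophilic α-ethyl enal 27 and the α-ethyl ylide 24 may be slow or lose E-selectivity. The fallback sets out from 27 and builds the diene terminus by cross-coupling instead of olefination. CBr4/PPh3 (Ramirez olefination) gives (3E,5R,6R,7R)-1,1-dibromo-6,8-bis(TBSO)-3,5-diethyl-7-methylocta-1,3-diene F3. Suzuki–Miyaura coupling with (E)-2-phenylvinylboronic acid (Pd(PPh3)4, K3PO4) reacts at the bromide trans to the chain and gives (2R,3R,4R,5E,7Z,9E)-8-bromo-1,3-bis(TBSO)-4,6-diethyl-2-methyl-10-phenyldeca-5,7,9-triene F4. Negishi coupling of F4 with Et2Zn (Pd(PtBu3)2) replaces the remaining bromide with retention and gives triene 33, where the route is rejoined.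

Third risk, step 23: the cycloaddition must join two fully substituted carbons and may stall or lose selectivity at 110 °C. The fallback sets out from tetraene ester 36, isolated by running the Wittig stage at 60–70 °C, and switches to a Lewis-acid-activated enal dienophile. iBu2AlH gives (2E,4R,5S,6R,7E,9E,11E)-5-(TBSO)-2,6,8,10-tetraethyl-4-methyl-12-phenyldodeca-2,7,9,11-tetraen-1-ol F5, and Dess–Martin oxidation gives the corresponding tetraenal F6. Me2AlCl (CH2Cl2, −78 to −20 °C) promotes the same aldehyde-endo intramolecular Diels–Alder reaction to (1R,2S,3R,3aS,4S,5R,7aS)-2-(TBSO)-1,4,5,7-tetraethyl-3-methyl-5-[(E)-2-phenylethenyl]-2,3,3a,4,5,7a-hexahydro-1H-indene-4-carbaldehyde F7. Pinnick oxidation (NaClO2, NaH2PO4, 2-methylbut-2-ene) gives the corresponding 2-(TBSO) carboxylic acid F8, aq. HF in MeCN gives the 2-hydroxy carboxylic acid F9, and Dess–Martin oxidation of F9 gives 40 directly.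

Further compounds
F1 | step 8 | 2,6-dimethylphenyl butanoate | CCCC(=O)Oc1c(C)cccc1C
F2 | step 8 | 2,6-dimethylphenyl (2S,3S,4R)-5-(TBSO)-2-ethyl-3-hydroxy-4-methylpentanoate | CC(C)(C)[Si](C)(C)OC[C@@H](C)[C@H](O)[C@H](CC)C(=O)Oc1c(C)cccc1C
F3 | step 17 | (3E,5R,6R,7R)-1,1-dibromo-6,8-bis(TBSO)-3,5-diethyl-7-methylocta-1,3-diene | CC(C)(C)[Si](C)(C)OC[C@@H](C)[C@H](O[Si](C)(C)C(C)(C)C)[C@H](CC)/C=C(CC)/C=C(Br)Br
F4 | step 17 | (2R,3R,4R,5E,7Z,9E)-8-bromo-1,3-bis(TBSO)-4,6-diethyl-2-methyl-10-phenyldeca-5,7,9-triene | CC(C)(C)[Si](C)(C)OC[C@@H](C)[C@H](O[Si](C)(C)C(C)(C)C)[C@H](CC)/C=C(CC)/C=C(Br)/C=C/c1ccccc1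
F5 | step 23 | (2E,4R,5S,6R,7E,9E,11E)-5-(TBSO)-2,6,8,10-tetraethyl-4-methyl-12-phenyldodeca-2,7,9,11-tetraen-1-ol | OC/C(CC)=C/[C@@H](C)[C@H](O[Si](C)(C)C(C)(C)C)[C@H](CC)/C=C(CC)/C=C(CC)/C=C/c1ccccc1
F6 | step 23 | (2E,4R,5S,6R,7E,9E,11E)-5-(TBSO)-2,6,8,10-tetraethyl-4-methyl-12-phenyldodeca-2,7,9,11-tetraenal | O=C/C(CC)=C/[C@@H](C)[C@H](O[Si](C)(C)C(C)(C)C)[C@H](CC)/C=C(CC)/C=C(CC)/C=C/c1ccccc1
F7 | step 23 | (1R,2S,3R,3aS,4S,5R,7aS)-2-(TBSO)-1,4,5,7-tetraethyl-3-methyl-5-[(E)-2-phenylethenyl]-2,3,3a,4,5,7a-hexahydro-1H-indene-4-carbaldehyde | CCC1=C[C@](/C=C/c2ccccc2)(CC)[C@@](CC)(C=O)[C@H]2[C@H]1[C@@H](CC)[C@@H](O[Si](C)(C)C(C)(C)C)[C@@H]2C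
F8 | step 23 | (1R,2S,3R,3aS,4S,5R,7aS)-2-(TBSO)-1,4,5,7-tetraethyl-3-methyl-5-[(E)-2-phenylethenyl]-2,3,3a,4,5,7a-hexahydro-1H-indene-4-carboxylic acid | CCC1=C[C@](/C=C/c2ccccc2)(CC)[C@@](CC)(C(=O)O)[C@H]2[C@H]1[C@@H](CC)[C@@H](O[Si](C)(C)C(C)(C)C)[C@@H]2C
F9 | step 23 | (1R,2S,3R,3aS,4S,5R,7aS)-1,4,5,7-tetraethyl-2-hydroxy-3-methyl-5-[(E)-2-phenylethenyl]-2,3,3a,4,5,7a-hexahydro-1H-indene-4-carboxylic acid | CCC1=C[C@](/C=C/c2ccccc2)(CC)[C@@](CC)(C(=O)O)[C@H]2[C@H]1[C@@H](CC)[C@@H](O)[C@@H]2C
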